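The rate constants of this reaction are not to hand, but dividing one rate by another removes time, and with it the size of any supply that feeds both products at a fixed split.

all flasks: partner 0.125 M
- blue: starting material 0.050 M; protic impurity 2.5 mM; run made earlier
- teal: starting material 0.050 M; protic impurity 3.8 mM; run made earlier
- amber: starting material 0.10 M; protic impurity 5 mM; run made earlier
- flask: starting material 0.050 M; protic impurity 5.00 mM; time 2.0 h

| run | time / min | isomer of the product / % | target / % | starting material / % |
|---|---|---|---|---|
| blue | 15.0 | 5 | 15 | 22 |
| blue | 30.0 | 7 | 25 | 18 |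
| blue | 40.0 | 12 | 27 | 14 |
| blue | 60.0 | 18 | 30 | 8 |
| blue | 80.0 | 22 | 28 | 7 |
| blue | 90.0 | 26 | 32 | 4 |
| teal | 8.00 | 0 | 10 | 30 |
| teal | 12.0 | 4 | 14 | 26 |
| teal | 20.0 | 5 | 20 | 20 |
| teal | 25.0 | 8 | 23 | 16 |
| teal | 40.0 | 11 | 27 | 16 |
| teal | 60.0 | 16 | 31 | 7 |
| teal | 90.0 | 23 | 28 | 2 |
| amber | 8.00 | 2 | 12 | 31 |
| amber | 25.0 | 6 | 17 | 22 |
| amber | 40.0 | 11 | 23 | 17 |
| amber | 60.0 | 15 | 23 | 6 |
| amber | 90.0 | 24 | 21 | 4 |

(standard deviation of a reading: 1.5 percentage points)



- share of isomer of the product in isomer of the product plus target at 3.0 min
- share of isomer of the product in isomer of the product plus target at 2.0 h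

Write z for isomer of the product over target, Q over P, both in percent of the starting material charged. Pooling the teal and amber readings up to 12.0 min gives 0.167, and this is b, the starting odds: isomer gained per target gained at the outset, a selectivity factor.

Anna holds a constant split. For her, Q and P grow side by side, z stays at b, and the share Q/(Q+P) stays 14.3% at both asked times.

Ben holds that target passes on to isomer, so z climbs. Pooling blue and teal, he reads 0.557 at 60.0 min and 0.817 at 90.0 min, higher than b. That is a factor of 1.47 in 30.0 min.

Blue and teal differ in protic impurity, yet at 90.0 min they read 0.812 and 0.821. So Ben carries them to the flask. He sets amber aside, with twice the starting material.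

Anna answers that 3.0 min lies before any reading, and there Ben has nothing better than b. My reckoning takes each where it is strong. For the flask at 3.0 min I take the share as 14.3%. I assume that the last 30.0 min multiplies z by the same factor once more, to 1.20, which puts the flask's share at 2.0 h at 54.5%.

The forecast, which expects “plus slow target-to-isomer conversion”, gives 14% (5% to 24%) and 60% (51% to 71%), the latter higher than my figure.

The flask gives 14.4% at 3.0 min and 54.6% at 2.0 h.

    starting material + partner → intermediate + by-product (k = 0.497 M⁻¹ min⁻¹)
    intermediate ⇌ target (K = 2.70, k = 0.171 min⁻¹)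
    intermediate ⇌ isomer of the product (K = 18.3, k = 0.0264 min⁻¹)
    starting material ⇌ dormant form (K = 1.40, k = 0.208 min⁻¹)
    starting material + protic impurity → quenched substrate (k = 2.28 M⁻¹ min⁻¹)
    starting material + target → side product (k = 0.672 M⁻¹ min⁻¹)

In the flask, z is 0.168 at 3.0 min, beside b, the value Anna's view gives there. By 2.0 h the flask's z is 1.20, so it has climbed as Ben held, and the flask holds as much isomer as target at 1.70 h. The neighbouring flask takes 0.50 M of partner, 4.00 times the flask's charge. Partner enters at the first step, ahead of both products, so my reckoning keeps b and again gives 14.3% at 3.0 min, and that neighbour gives 14.4%. At 2.0 h that neighbour's share is 59.1%.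

The numbers in the tables were computed with made-up constants, noise included.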